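**Plan**

- The target is (5S)-5-hydroxy-1,7-bis(4-hydroxy-3-methoxyphenyl)heptan-3-one, an open chain with one stereocentre and no ring to form.
- Enabling feature: carbonyl carbon C3 is flanked by the CH2 groups C2 and C4, and C1–C2 with its guaiacyl ring is what remains of dihydroferulic acid once CO2 is lost.
- Retrosynthesis: cut C2–C3 first (acyl carbon of a C3–C7 thioester against a 2-arylethyl radical from a redox-active ester), then cut C4–C5 of the C3–C7 acid (two-carbon malonate homologation). Both halves then come from O-benzyl dihydroferulic acid.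
- Forward: benzylation; one portion becomes the N-acyloxyphthalimide, the other is homologated, hydrogenated, silylated, saponified and thioesterified; the chain is joined at C2–C3 at a cathode under nickel catalysis; desilylation and hydrogenolysis finish.
- Stereochemistry: C5 (S) is set by hydrogenation of the β-keto ester with RuCl2[(S)-BINAP] and is never a reacting centre afterwards.

Key step: step 8

Remark: locants C1–C7 are those of the heptan-3-one chain of the target. The electrolysis in step 8 is assumed to run in an undivided cell against a sacrificial zinc anode, so zinc is the terminal electron source.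

Step 1
Reactants: 1 3-(4-hydroxy-3-methoxyphenyl)propanoic acid (dihydroferulic acid)
Product: 3 3-(4-benzyloxy-3-methoxyphenyl)propanoic acid, via benzyl ester benzyl ether 2 (not isolated)
Conditions: BnBr (2.3 equiv), K2CO3, DMF, 60 °C; then aq NaOH, MeOH, 60 °C; aq HCl work-up
Reagents that add atoms: benzyl bromide, BrCc1ccccc1; sodium hydroxide, [Na+].[OH-]
Why: Williamson etherification of the phenoxide (with concurrent O-benzylation of the carboxylate) followed by saponification of the benzyl ester in the same pot should leave only the hydroxide-stable aryl benzyl ether.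

Step 2
Reactants: 3 3-(4-benzyloxy-3-methoxyphenyl)propanoic acid; 4 N-hydroxyphthalimide
Product: 5 1,3-dioxoisoindolin-2-yl 3-(4-benzyloxy-3-methoxyphenyl)propanoate
Conditions: DIC, DMAP (cat.), CH2Cl2, rt
Reagents that add atoms: none
Why: Steglich-type carbodiimide esterification is the standard way to make N-acyloxyphthalimide redox-active esters, and the benzyl ether is inert to it.

Step 3
Reactants: 3 3-(4-benzyloxy-3-methoxyphenyl)propanoic acid; 6 potassium methyl malonate
Product: 9 methyl 5-(4-benzyloxy-3-methoxyphenyl)-3-oxopentanoate, via acyl imidazolide 7 (not isolated), via acylmalonate half-ester 8 (not isolated)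
Conditions: CDI, THF, rt; then MgCl2, Et3N, MeCN, rt to 45 °C; aq HCl work-up
Reagents that add atoms: none
Why: Masamune–Brooks homologation, in which the magnesium enolate of the malonate half-ester is C-acylated by the acyl imidazolide and the acylmalonate loses CO2 on acidification, should give the β-keto ester without any strong base.

Step 4
Reactants: 9 methyl 5-(4-benzyloxy-3-methoxyphenyl)-3-oxopentanoate
Product: 10 methyl (3S)-5-(4-benzyloxy-3-methoxyphenyl)-3-hydroxypentanoate
Conditions: H2 (50 atm), RuCl2[(S)-BINAP] (0.5 mol %), MeOH, 50 °C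
Reagents that add atoms: none
Why: Noyori asymmetric hydrogenation, in which the ester carbonyl chelates ruthenium and the (S)-BINAP ligand directs hydride to the ketone face that gives the 3S alcohol (the sense in which methyl acetoacetate gives methyl (S)-3-hydroxybutanoate), should set C5 of the target, and this homogeneous catalyst does not cleave aryl benzyl ethers.

Step 5
Reactants: 10 methyl (3S)-5-(4-benzyloxy-3-methoxyphenyl)-3-hydroxypentanoate
Product: 11 methyl (3S)-5-(4-benzyloxy-3-methoxyphenyl)-3-(tert-butyldimethylsilyloxy)pentanoate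
Conditions: TBSCl, imidazole, DMF, rt
Reagents that add atoms: tert-butyldimethylsilyl chloride, CC(C)(C)[Si](C)(C)Cl
Why: Corey silylation of a secondary alcohol with the imidazole-activated silyl chloride does not touch the stereocentre.

Step 6
Reactants: 11 methyl (3S)-5-(4-benzyloxy-3-methoxyphenyl)-3-(tert-butyldimethylsilyloxy)pentanoate
Product: 12 (3S)-5-(4-benzyloxy-3-methoxyphenyl)-3-(tert-butyldimethylsilyloxy)pentanoic acid
Conditions: LiOH·H2O, THF/MeOH/H2O, 0 °C to rt; then cold dilute HCl to pH 4
Reagents that add atoms: lithium hydroxide, [Li+].[OH-]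
Why: Saponification of the unhindered methyl ester should outrun E1cB loss of the silyloxy group at this temperature, and a secondary TBS ether tolerates LiOH.

Step 7
Reactants: 12 (3S)-5-(4-benzyloxy-3-methoxyphenyl)-3-(tert-butyldimethylsilyloxy)pentanoic acid
Product: 13 S-(pyridin-2-yl) (3S)-5-(4-benzyloxy-3-methoxyphenyl)-3-(tert-butyldimethylsilyloxy)pentanethioate
Conditions: 2,2'-dipyridyl disulfide, PPh3, CH2Cl2, rt
Reagents that add atoms: 2,2'-dipyridyl disulfide, c1ccc(SSc2ccccn2)nc1
Why: Mukaiyama redox condensation, in which the acyloxyphosphonium ion is intercepted by pyridine-2-thiolate under neutral conditions, should give the thioester without endangering the β-silyloxy centre.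

Step 8
Reactants: 5 1,3-dioxoisoindolin-2-yl 3-(4-benzyloxy-3-methoxyphenyl)propanoate; 13 S-(pyridin-2-yl) (3S)-5-(4-benzyloxy-3-methoxyphenyl)-3-(tert-butyldimethylsilyloxy)pentanethioate
Product: 14 (5S)-1,7-bis(4-benzyloxy-3-methoxyphenyl)-5-(tert-butyldimethylsilyloxy)heptan-3-one
Conditions: NiBr2(dme) (10 mol %), 4,4'-di-tert-butyl-2,2'-bipyridine (12 mol %), LiBr, DMA, undivided cell, reticulated vitreous carbon cathode, sacrificial Zn anode, constant current, rt, argon; 5 (1.5 equiv) added in portions; aq NH4Cl work-up
Reagents that add atoms: none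
Why: Proposed new method: the closest known reaction is the nickel-catalysed reductive decarboxylative coupling of N-acyloxyphthalimides with S-2-pyridyl thioesters driven by zinc powder, and here the same catalyst system is turned over at a carbon cathode against a sacrificial zinc anode, as in nickel-electrocatalytic decarboxylative couplings of such redox-active esters with other electrophiles. Zerovalent nickel carrying the bipyridine ligand, formed at the cathode, inserts into the acyl–sulfur bond of 13 (helped by the pyridyl nitrogen and by zinc dications released from the anode) to give an acyl thiolate complex of divalent nickel, while single-electron reduction of 5 by low-valent nickel or at the electrode fragments it into phthalimide anion, CO2 and the primary 2-arylethyl radical. Capture of this radical by the acyl complex gives an acyl alkyl complex of trivalent nickel, which reductively eliminates the C2–C3 bond of ketone 14, and the monovalent nickel left over is reduced again at the cathode. No ring closes and no stereocentre is made: the radical carbon is primary, and the silyloxy-bearing carbon (C5 of 14) lies beta to the acyl carbon, away from the metal-bound centre, so its S configuration is carried through. The step needs cross-coupling to win over radical dimerisation, hydrodecarboxylation and decarbonylation of the acyl complex; this rests on the different activation of the two partners (two-electron insertion for the thioester, one-electron reduction for the phthalimide ester), on the slow loss of CO from a primary alkanoyl nickel species, on portionwise addition of an excess of 5 at controlled current, and on the silyl ether, which keeps the C5 oxygen from attacking the activated acyl group.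

Step 9
Reactants: 14 (5S)-1,7-bis(4-benzyloxy-3-methoxyphenyl)-5-(tert-butyldimethylsilyloxy)heptan-3-one
Product: 15 (5S)-1,7-bis(4-benzyloxy-3-methoxyphenyl)-5-hydroxyheptan-3-one
Conditions: HF·pyridine, pyridine, THF, 0 °C to rt
Reagents that add atoms: none
Why: Fluoride-mediated desilylation under pyridine-buffered, weakly acidic conditions is chosen over basic fluoride sources so that the β-hydroxy ketone should neither dehydrate nor undergo retro-aldol cleavage.

Step 10
Reactants: 15 (5S)-1,7-bis(4-benzyloxy-3-methoxyphenyl)-5-hydroxyheptan-3-one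
Product: 16 (5S)-5-hydroxy-1,7-bis(4-hydroxy-3-methoxyphenyl)heptan-3-one
Conditions: H2 (1 atm), 10% Pd/C, EtOAc, rt
Reagents that add atoms: none
Why: Heterogeneous hydrogenolysis of the two aryl benzyl ethers should proceed without reducing the dialkyl ketone or the secondary alcohol, neither of which is benzylic.

**Compound list**

1 | 3-(4-hydroxy-3-methoxyphenyl)propanoic acid (dihydroferulic acid) | COc1cc(CCC(=O)O)ccc1O | starting material
2 | benzyl 3-(4-benzyloxy-3-methoxyphenyl)propanoate (formed in the flask in step 1) | COc1cc(CCC(=O)OCc2ccccc2)ccc1OCc1ccccc1 | intermediate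
3 | 3-(4-benzyloxy-3-methoxyphenyl)propanoic acid | COc1cc(CCC(=O)O)ccc1OCc1ccccc1 | intermediate
4 | N-hydroxyphthalimide | O=C1c2ccccc2C(=O)N1O | starting material
5 | 1,3-dioxoisoindolin-2-yl 3-(4-benzyloxy-3-methoxyphenyl)propanoate | O=C(CCc1ccc(OCc2ccccc2)c(OC)c1)ON1C(=O)c2ccccc2C1=O | intermediate
6 | potassium methyl malonate (potassium 3-methoxy-3-oxopropanoate) | COC(=O)CC(=O)[O-].[K+] | starting material
7 | 1-[3-(4-benzyloxy-3-methoxyphenyl)propanoyl]imidazole (formed in the flask in step 3) | O=C(CCc1ccc(OCc2ccccc2)c(OC)c1)n1ccnc1 | intermediate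
8 | 5-(4-benzyloxy-3-methoxyphenyl)-2-(methoxycarbonyl)-3-oxopentanoic acid, present as its magnesium chelate (formed in the flask in step 3) | COC(=O)C(C(=O)O)C(=O)CCc1ccc(OCc2ccccc2)c(OC)c1 | intermediate
9 | methyl 5-(4-benzyloxy-3-methoxyphenyl)-3-oxopentanoate | COC(=O)CC(=O)CCc1ccc(OCc2ccccc2)c(OC)c1 | intermediate
10 | methyl (3S)-5-(4-benzyloxy-3-methoxyphenyl)-3-hydroxypentanoate | COC(=O)C[C@@H](O)CCc1ccc(OCc2ccccc2)c(OC)c1 | intermediate
11 | methyl (3S)-5-(4-benzyloxy-3-methoxyphenyl)-3-(tert-butyldimethylsilyloxy)pentanoate | COC(=O)C[C@@H](O[Si](C)(C)C(C)(C)C)CCc1ccc(OCc2ccccc2)c(OC)c1 | intermediate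
12 | (3S)-5-(4-benzyloxy-3-methoxyphenyl)-3-(tert-butyldimethylsilyloxy)pentanoic acid | OC(=O)C[C@@H](O[Si](C)(C)C(C)(C)C)CCc1ccc(OCc2ccccc2)c(OC)c1 | intermediate
13 | S-(pyridin-2-yl) (3S)-5-(4-benzyloxy-3-methoxyphenyl)-3-(tert-butyldimethylsilyloxy)pentanethioate | O=C(C[C@@H](O[Si](C)(C)C(C)(C)C)CCc1ccc(OCc2ccccc2)c(OC)c1)Sc1ccccn1 | intermediate
14 | (5S)-1,7-bis(4-benzyloxy-3-methoxyphenyl)-5-(tert-butyldimethylsilyloxy)heptan-3-one | COc1cc(CCC(=O)C[C@@H](O[Si](C)(C)C(C)(C)C)CCc2ccc(OCc3ccccc3)c(OC)c2)ccc1OCc1ccccc1 | intermediate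
15 | (5S)-1,7-bis(4-benzyloxy-3-methoxyphenyl)-5-hydroxyheptan-3-one | COc1cc(CCC(=O)C[C@@H](O)CCc2ccc(OCc3ccccc3)c(OC)c2)ccc1OCc1ccccc1 | intermediate
16 | (5S)-5-hydroxy-1,7-bis(4-hydroxy-3-methoxyphenyl)heptan-3-one | COc1cc(CCC(=O)C[C@@H](O)CCc2ccc(O)c(OC)c2)ccc1O | target

**Step count and risks**

Total: 10 steps. Longest linear sequence: 9 steps (steps 1, 3, 4, 5, 6, 7, 8, 9, 10) from dihydroferulic acid.

Steps most likely to fail:

1. Step 8 (cathodic nickel coupling). The 2-arylethyl radical may dimerise or be reduced to the alkane faster than the acyl nickel species captures it, 5 may be reduced at the bare electrode away from the catalyst, or nickel turnover at the cathode may stall. The fallback forms the same C2–C3 bond by two-electron chemistry. It sets out from benzyl ester 2 (isolated after the alkylation stage of step 1 instead of being saponified) and acid 12, and comes back at target 16.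
   - Acid 12 is activated with CDI in THF to 1-[(3S)-5-(4-benzyloxy-3-methoxyphenyl)-3-(tert-butyldimethylsilyloxy)pentanoyl]imidazole F1.
   - The lithium enolate of 2 (two equivalents, LiN(SiMe3)2, THF, −78 °C) is acylated by F1 in a crossed Claisen condensation. This should give benzyl (5S)-2-[(4-benzyloxy-3-methoxyphenyl)methyl]-7-(4-benzyloxy-3-methoxyphenyl)-5-(tert-butyldimethylsilyloxy)-3-oxoheptanoate F2, as both C2 epimers, which does not matter.
   - Hydrogenolysis (H2, Pd/C, EtOAc) removes the benzyl ester and both aryl benzyl ethers to give (5S)-5-(tert-butyldimethylsilyloxy)-2-[(4-hydroxy-3-methoxyphenyl)methyl]-7-(4-hydroxy-3-methoxyphenyl)-3-oxoheptanoic acid F3.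
   - F3 loses CO2 on gentle warming to give (5S)-5-(tert-butyldimethylsilyloxy)-1,7-bis(4-hydroxy-3-methoxyphenyl)heptan-3-one F4.
   - HF·pyridine, as in step 9, then gives 16.

2. Step 9 (desilylation). Acid- or fluoride-induced dehydration of the freed β-hydroxy ketone to the conjugated enone, or retro-aldol cleavage, may compete with silyl removal. The fallback replaces the silyl ether by a benzyl ether that falls in the final hydrogenolysis, so no desilylation is needed. It sets out from hydroxy ester 10 and comes back at target 16.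
   - 10 is benzylated under neutral conditions (BnBr, Ag2O, CH2Cl2) to methyl (3S)-3-(benzyloxy)-5-(4-benzyloxy-3-methoxyphenyl)pentanoate F5.
   - Saponification as in step 6 gives (3S)-3-(benzyloxy)-5-(4-benzyloxy-3-methoxyphenyl)pentanoic acid F6.
   - Thioesterification as in step 7 gives S-(pyridin-2-yl) (3S)-3-(benzyloxy)-5-(4-benzyloxy-3-methoxyphenyl)pentanethioate F7.
   - Coupling with 5 as in step 8 gives (5S)-5-(benzyloxy)-1,7-bis(4-benzyloxy-3-methoxyphenyl)heptan-3-one F8.
   - One hydrogenolysis (H2, Pd(OH)2/C, EtOAc/EtOH) removes all three benzyl groups and gives 16.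

3. Step 6 (saponification). Hydroxide may trigger E1cB loss of the silyloxy group or partial desilylation before the ester is cleaved. The fallback hydrolyses before silylating, so no β-silyloxy ester ever meets hydroxide. It sets out from hydroxy ester 10 and comes back at acid 12.
   - 10 is saponified (LiOH, THF/H2O) to (3S)-5-(4-benzyloxy-3-methoxyphenyl)-3-hydroxypentanoic acid F9.
   - F9 is bis-silylated (excess TBSCl, imidazole, DMF) to tert-butyldimethylsilyl (3S)-5-(4-benzyloxy-3-methoxyphenyl)-3-(tert-butyldimethylsilyloxy)pentanoate F10.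
   - The silyl ester alone is cleaved with K2CO3 in aqueous methanol at 0 °C to give 12.

**Further compounds**

F1 | step 8 | 1-[(3S)-5-(4-benzyloxy-3-methoxyphenyl)-3-(tert-butyldimethylsilyloxy)pentanoyl]imidazole | O=C(C[C@@H](O[Si](C)(C)C(C)(C)C)CCc1ccc(OCc2ccccc2)c(OC)c1)n1ccnc1
F2 | step 8 | benzyl (5S)-2-[(4-benzyloxy-3-methoxyphenyl)methyl]-7-(4-benzyloxy-3-methoxyphenyl)-5-(tert-butyldimethylsilyloxy)-3-oxoheptanoate (C2 epimers) | COc1cc(CC(C(=O)OCc2ccccc2)C(=O)C[C@@H](O[Si](C)(C)C(C)(C)C)CCc2ccc(OCc3ccccc3)c(OC)c2)ccc1OCc1ccccc1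
F3 | step 8 | (5S)-5-(tert-butyldimethylsilyloxy)-2-[(4-hydroxy-3-methoxyphenyl)methyl]-7-(4-hydroxy-3-methoxyphenyl)-3-oxoheptanoic acid (C2 epimers) | COc1cc(CC(C(=O)O)C(=O)C[C@@H](O[Si](C)(C)C(C)(C)C)CCc2ccc(O)c(OC)c2)ccc1O
F4 | step 8 | (5S)-5-(tert-butyldimethylsilyloxy)-1,7-bis(4-hydroxy-3-methoxyphenyl)heptan-3-one | COc1cc(CCC(=O)C[C@@H](O[Si](C)(C)C(C)(C)C)CCc2ccc(O)c(OC)c2)ccc1O
F5 | step 9 | methyl (3S)-3-(benzyloxy)-5-(4-benzyloxy-3-methoxyphenyl)pentanoate | COC(=O)C[C@@H](OCc1ccccc1)CCc1ccc(OCc2ccccc2)c(OC)c1
F6 | step 9 | (3S)-3-(benzyloxy)-5-(4-benzyloxy-3-methoxyphenyl)pentanoic acid | OC(=O)C[C@@H](OCc1ccccc1)CCc1ccc(OCc2ccccc2)c(OC)c1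
F7 | step 9 | S-(pyridin-2-yl) (3S)-3-(benzyloxy)-5-(4-benzyloxy-3-methoxyphenyl)pentanethioate | O=C(C[C@@H](OCc1ccccc1)CCc1ccc(OCc2ccccc2)c(OC)c1)Sc1ccccn1
F8 | step 9 | (5S)-5-(benzyloxy)-1,7-bis(4-benzyloxy-3-methoxyphenyl)heptan-3-one | COc1cc(CCC(=O)C[C@@H](OCc2ccccc2)CCc2ccc(OCc3ccccc3)c(OC)c2)ccc1OCc1ccccc1
F9 | step 6 | (3S)-5-(4-benzyloxy-3-methoxyphenyl)-3-hydroxypentanoic acid | OC(=O)C[C@@H](O)CCc1ccc(OCc2ccccc2)c(OC)c1
F10 | step 6 | tert-butyldimethylsilyl (3S)-5-(4-benzyloxy-3-methoxyphenyl)-3-(tert-butyldimethylsilyloxy)pentanoate | CC(C)(C)[Si](C)(C)OC(=O)C[C@@H](O[Si](C)(C)C(C)(C)C)CCc1ccc(OCc2ccccc2)c(OC)c1
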